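**Retrosynthetic overview**

1. The target comes from its O-triisopropylsilyl ether by desilylation. Both primary alcohols (C9–OH and the allylic alcohol) come from one i-Bu2AlH reduction of a C3 ethyl ester and an (E)-cinnamate ester, and the cinnamate comes from Wittig olefination of a C5 aldehyde.
2. Key disconnection: C3–C3a and C2–C3 of the dihydrofuran ring. The feature used is that C3 is one carbon, carrying C9, that bridges the ring A carbon C3a and the O-benzylic carbon C2, while C3a and C2 are already joined through C7a–O1. In the open aryl benzyl ether a C3a–Br bond and a C2–H bond can therefore be held by one palladium in a five-membered palladacycle, and C3 with its ester is inserted as the carbene carbon of ethyl diazoacetate ([4+1]).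
3. The ether comes from Mitsunobu coupling of 5-bromovanillin (ring A) with the silylated benzyl alcohol made from syringaldehyde (ring B); the formyl group is masked as a 1,3-dioxolane for the annulation.
4. Ring order: rings A and B are bought as the two aromatic aldehydes. The dihydrofuran ring is the only ring formed (step 5), where C2 is set by the chiral ligand and C3 by equilibration to trans.

Key step: step 5

Remarks on the chemistry (assumptions):
- The formyl group is carried through step 5 as a dioxolane. Ethyl diazoacetate adds to aldehydes under basic conditions, and a para-formyl group would make O1 a good leaving group for β-elimination from the C3 ester enolate.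
- The sense of induction of a new catalytic C–H cleavage cannot be predicted. The first experiment shows which ligand enantiomer gives 2R.
- Mitsunobu coupling replaces a labile 4-silyloxybenzyl bromide, and a base-free Wittig reaction replaces a base-mediated olefination.

**Route**

Step 1
Reactants: 1 syringaldehyde
Product: 2 3,5-dimethoxy-4-(triisopropylsilyloxy)benzaldehyde
Conditions: TIPSCl, imidazole, DMAP (cat.), DMF, rt
Reagents that add atoms: triisopropylsilyl chloride, CC(C)[Si](Cl)(C(C)C)C(C)C
Why: O-silylation of an acidic phenol (substitution at silicon) should go cleanly, and the two flanking methoxy groups make the aryl silyl ether robust towards the later base and hydride steps.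

Step 2
Reactants: 2 3,5-dimethoxy-4-(triisopropylsilyloxy)benzaldehyde
Product: 3 [3,5-dimethoxy-4-(triisopropylsilyloxy)phenyl]methanol
Conditions: NaBH4, MeOH–THF, 0 °C
Reagents that add atoms: none
Why: Borohydride reduction of an aromatic aldehyde to the benzylic alcohol leaves the aryl silyl ether untouched.

Step 3
Reactants: 3 [3,5-dimethoxy-4-(triisopropylsilyloxy)phenyl]methanol; 4 5-bromovanillin
Product: 5 3-bromo-4-{[3,5-dimethoxy-4-(triisopropylsilyloxy)benzyl]oxy}-5-methoxybenzaldehyde
Conditions: PPh3, DIAD, THF, 0 °C → rt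
Reagents that add atoms: none
Why: Mitsunobu etherification, in which the alkoxyphosphonium ion of the primary benzylic alcohol is displaced by the acidic phenoxide of 4 (acidified by the para-formyl and ortho-bromo groups).

Step 4
Reactants: 5 3-bromo-4-{[3,5-dimethoxy-4-(triisopropylsilyloxy)benzyl]oxy}-5-methoxybenzaldehyde
Product: 6 2-(3-bromo-4-{[3,5-dimethoxy-4-(triisopropylsilyloxy)benzyl]oxy}-5-methoxyphenyl)-1,3-dioxolane
Conditions: ethylene glycol, PPTS (cat.), benzene, reflux (Dean–Stark)
Reagents that add atoms: ethylene glycol, OCCO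
Why: Acetalisation with azeotropic removal of water under a weak pyridinium acid, which should spare the benzyl aryl ether and the aryl silyl ether.

Step 5
Reactants: 6 2-(3-bromo-4-{[3,5-dimethoxy-4-(triisopropylsilyloxy)benzyl]oxy}-5-methoxyphenyl)-1,3-dioxolane; 7 ethyl diazoacetate
Product: 9 ethyl (2R,3R)-trans-2-[3,5-dimethoxy-4-(triisopropylsilyloxy)phenyl]-5-(1,3-dioxolan-2-yl)-7-methoxy-2,3-dihydro-1-benzofuran-3-carboxylate, via cis ester 8 (not isolated)
Conditions: Pd(OAc)2 (10 mol%), Taddol-derived N,N-dimethylphosphoramidite (20 mol%, the antipode that gives 2R), CsOPiv (30 mol%), Cs2CO3 (1.5 equiv), 4 Å MS, toluene, 90 °C, 7 (2.5 equiv) by syringe pump over 10 h; filter, then NaOEt (0.2 equiv), EtOH, 0 °C → rt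
Reagents that add atoms: none
Why: Proposed new method: zerovalent palladium (from Pd(OAc)2 and the phosphoramidite) inserts into the C3a–Br bond of 6, pivalate-assisted concerted metalation–deprotonation removes one of the two enantiotopic C2–H atoms (benzylic and α to O1) to give the five-membered C,C-palladacycle (Pd, C3a, C7a, O1, C2), the carbene formed from 7 with loss of N2 undergoes migratory insertion into the Pd–aryl bond, and C2–C3 reductive elimination from the resulting six-membered palladacycle releases the product and zerovalent palladium. The closest known reaction types are the [4+1] annulation of five-membered C,C-palladacycles from C(sp3)–H activation with diazo esters and the enantioselective palladium-catalysed C(sp3)–H arylation with chiral monodentate phosphorus ligands and carboxylate bases; neither has been shown on the O-benzylic methylene of an aryl benzyl ether, nor in enantioselective form with carbene insertion. The dihydrofuran ring is closed by C(sp3)–C(sp3) reductive elimination at divalent palladium, not by a polar cyclisation, so C3 enters as a one-carbon unit between C3a and C2. C2 (R) is fixed at the C–H cleavage by the chiral ligand and is not acidic afterwards, whereas C3 is set under thermodynamic control, the kinetically co-formed cis ester 8 being epimerised by Cs2CO3 and then catalytic NaOEt to the trans ester 9 (3R). The step needs cleavage of C2–H in preference to the ortho C–H bonds of ring B (which would lead through a seven-membered palladacycle to a 6H-benzo[c]chromene); the substrate helps because each of those ortho hydrogens is flanked by a methoxy group that would end up in the bay region of the biaryl, and because C2 has no β-hydrogen, so the palladacycle cannot collapse by β-hydride elimination. Slow addition of 7 keeps carbene dimerisation and direct aryl–carbene coupling slower than C–H cleavage, and the dioxolane keeps a formyl group away from the diazo ester and leaves O1 a poor leaving group for ring opening of the ester enolate.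

Step 6
Reactants: 9 ethyl (2R,3R)-trans-2-[3,5-dimethoxy-4-(triisopropylsilyloxy)phenyl]-5-(1,3-dioxolan-2-yl)-7-methoxy-2,3-dihydro-1-benzofuran-3-carboxylate
Product: 10 ethyl (2R,3R)-trans-2-[3,5-dimethoxy-4-(triisopropylsilyloxy)phenyl]-5-formyl-7-methoxy-2,3-dihydro-1-benzofuran-3-carboxylate
Conditions: PPTS (cat.), acetone–H2O, 40 °C
Reagents that add atoms: water, O
Why: Acid-catalysed acetal hydrolysis of an electron-rich aryl dioxolane is fast under weak acid, which does not enolise the C3 ester or cleave the aryl silyl ether.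

Step 7
Reactants: 10 ethyl (2R,3R)-trans-2-[3,5-dimethoxy-4-(triisopropylsilyloxy)phenyl]-5-formyl-7-methoxy-2,3-dihydro-1-benzofuran-3-carboxylate; 11 ethyl (triphenylphosphoranylidene)acetate
Product: 12 ethyl (2R,3R)-trans-2-[3,5-dimethoxy-4-(triisopropylsilyloxy)phenyl]-5-[(E)-3-ethoxy-3-oxoprop-1-en-1-yl]-7-methoxy-2,3-dihydro-1-benzofuran-3-carboxylate
Conditions: toluene, 60 °C
Reagents that add atoms: none
Why: Wittig olefination with a stabilised ylide should give the (E)-cinnamate from an aromatic aldehyde, and no added base reaches the C3–H of the formyl-activated dihydrobenzofuran ester.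

Step 8
Reactants: 12 ethyl (2R,3R)-trans-2-[3,5-dimethoxy-4-(triisopropylsilyloxy)phenyl]-5-[(E)-3-ethoxy-3-oxoprop-1-en-1-yl]-7-methoxy-2,3-dihydro-1-benzofuran-3-carboxylate
Product: 13 (E)-3-{(2R,3S)-2-[3,5-dimethoxy-4-(triisopropylsilyloxy)phenyl]-3-(hydroxymethyl)-7-methoxy-2,3-dihydro-1-benzofuran-5-yl}prop-2-en-1-ol
Conditions: i-Bu2AlH (6 equiv), CH2Cl2, −78 → −20 °C; aq. potassium sodium tartrate (KNaC4H4O6)
Reagents that add atoms: none
Why: Aluminium hydride reduction converts the saturated C3 ester into the C9 alcohol and the enoate by 1,2-reduction into the allylic alcohol; no stereocentre is touched, and the C3 descriptor changes from R to S only through the change in substituent priority.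

Step 9
Reactants: 13 (E)-3-{(2R,3S)-2-[3,5-dimethoxy-4-(triisopropylsilyloxy)phenyl]-3-(hydroxymethyl)-7-methoxy-2,3-dihydro-1-benzofuran-5-yl}prop-2-en-1-ol
Product: 14 4-{(2R,3S)-3-(hydroxymethyl)-5-[(E)-3-hydroxyprop-1-en-1-yl]-7-methoxy-2,3-dihydro-1-benzofuran-2-yl}-2,6-dimethoxyphenol (CNP0191372.2)
Conditions: Bu4NF (1.2 equiv), AcOH (1.2 equiv), THF, 0 °C
Reagents that add atoms: none
Why: Fluoride-mediated cleavage of the aryl silyl ether is driven by the Si–F bond, and the acetic acid buffer protonates the phenoxide at once so that C2–O1 is not opened through a para-quinone methide.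

**Compound list**

1 | syringaldehyde | COc1cc(C=O)cc(OC)c1O | starting material
2 | 3,5-dimethoxy-4-(triisopropylsilyloxy)benzaldehyde | COc1cc(C=O)cc(OC)c1O[Si](C(C)C)(C(C)C)C(C)C | intermediate
3 | [3,5-dimethoxy-4-(triisopropylsilyloxy)phenyl]methanol | COc1cc(CO)cc(OC)c1O[Si](C(C)C)(C(C)C)C(C)C | intermediate
4 | 5-bromovanillin (3-bromo-4-hydroxy-5-methoxybenzaldehyde) | COc1cc(C=O)cc(Br)c1O | starting material
5 | 3-bromo-4-{[3,5-dimethoxy-4-(triisopropylsilyloxy)benzyl]oxy}-5-methoxybenzaldehyde | COc1cc(COc2c(Br)cc(C=O)cc2OC)cc(OC)c1O[Si](C(C)C)(C(C)C)C(C)C | intermediate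
6 | 2-(3-bromo-4-{[3,5-dimethoxy-4-(triisopropylsilyloxy)benzyl]oxy}-5-methoxyphenyl)-1,3-dioxolane | COc1cc(COc2c(Br)cc(C3OCCO3)cc2OC)cc(OC)c1O[Si](C(C)C)(C(C)C)C(C)C | intermediate
7 | ethyl diazoacetate | CCOC(=O)C=[N+]=[N-] | starting material
8 | ethyl (2R,3S)-cis-2-[3,5-dimethoxy-4-(triisopropylsilyloxy)phenyl]-5-(1,3-dioxolan-2-yl)-7-methoxy-2,3-dihydro-1-benzofuran-3-carboxylate (not isolated) | COc1cc([C@@H]2Oc3c(OC)cc(C4OCCO4)cc3[C@@H]2C(=O)OCC)cc(OC)c1O[Si](C(C)C)(C(C)C)C(C)C | intermediate
9 | ethyl (2R,3R)-trans-2-[3,5-dimethoxy-4-(triisopropylsilyloxy)phenyl]-5-(1,3-dioxolan-2-yl)-7-methoxy-2,3-dihydro-1-benzofuran-3-carboxylate | COc1cc([C@@H]2Oc3c(OC)cc(C4OCCO4)cc3[C@H]2C(=O)OCC)cc(OC)c1O[Si](C(C)C)(C(C)C)C(C)C | intermediate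
10 | ethyl (2R,3R)-trans-2-[3,5-dimethoxy-4-(triisopropylsilyloxy)phenyl]-5-formyl-7-methoxy-2,3-dihydro-1-benzofuran-3-carboxylate | COc1cc([C@@H]2Oc3c(OC)cc(C=O)cc3[C@H]2C(=O)OCC)cc(OC)c1O[Si](C(C)C)(C(C)C)C(C)C | intermediate
11 | ethyl (triphenylphosphoranylidene)acetate | CCOC(=O)C=P(c1ccccc1)(c1ccccc1)c1ccccc1 | starting material
12 | ethyl (2R,3R)-trans-2-[3,5-dimethoxy-4-(triisopropylsilyloxy)phenyl]-5-[(E)-3-ethoxy-3-oxoprop-1-en-1-yl]-7-methoxy-2,3-dihydro-1-benzofuran-3-carboxylate | COc1cc([C@@H]2Oc3c(OC)cc(/C=C/C(=O)OCC)cc3[C@H]2C(=O)OCC)cc(OC)c1O[Si](C(C)C)(C(C)C)C(C)C | intermediate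
13 | (E)-3-{(2R,3S)-2-[3,5-dimethoxy-4-(triisopropylsilyloxy)phenyl]-3-(hydroxymethyl)-7-methoxy-2,3-dihydro-1-benzofuran-5-yl}prop-2-en-1-ol | COc1cc([C@@H]2Oc3c(OC)cc(/C=C/CO)cc3[C@H]2CO)cc(OC)c1O[Si](C(C)C)(C(C)C)C(C)C | intermediate
14 | 4-{(2R,3S)-3-(hydroxymethyl)-5-[(E)-3-hydroxyprop-1-en-1-yl]-7-methoxy-2,3-dihydro-1-benzofuran-2-yl}-2,6-dimethoxyphenol | COc1cc([C@@H]2Oc3c(OC)cc(/C=C/CO)cc3[C@H]2CO)cc(OC)c1O | target

**Step count and risks**

Total step count: 9. Longest linear sequence: 9 steps (1 → 14); compounds 4, 7 and 11 are bought.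

Steps most likely to fail:

Step 5 (proposed new method). What may go wrong:
- palladium cleaves an ortho C–H bond of ring B instead of C2–H and closes a six-membered biaryl ether ring;
- the arylpalladium bromide is intercepted by the carbene or is reduced before C–H cleavage;
- the carbene dimerises;
- the ligand discriminates poorly between the two enantiotopic C2 hydrogens;
- the product ester opens by β-elimination of O1 under the base.

Fallback, all known chemistry, setting out from 6:
- Palladium-catalysed α-arylation of the Reformatsky reagent BrZnCH2CO2Et (Pd(dba)2, P(t-Bu)3, THF) should give ethyl 2-[2-{[3,5-dimethoxy-4-(triisopropylsilyloxy)benzyl]oxy}-5-(1,3-dioxolan-2-yl)-3-methoxyphenyl]acetate F1.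
- Regitz diazo transfer (4-acetamidobenzenesulfonyl azide, DBU, MeCN) would convert it into ethyl 2-diazo-2-[2-{[3,5-dimethoxy-4-(triisopropylsilyloxy)benzyl]oxy}-5-(1,3-dioxolan-2-yl)-3-methoxyphenyl]acetate F2.
- Intramolecular carbene insertion into the O-benzylic C2–H bond, catalysed by a chiral dirhodium carboxylate (Rh2(S-PTTL)4, dirhodium tetrakis[N-phthaloyl-tert-leucinate], or its mirror image, whichever antipode gives 2R; toluene, −60 °C), should give the cis ester with C2 set by the catalyst.
- The route is rejoined at 8, which the NaOEt treatment of step 5 epimerises to 9.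

Step 4. What may go wrong: acid-promoted ionisation of the electron-rich benzyl aryl ether, which carries a good phenoxide leaving group while the formyl group is free, so that the ether is cleaved faster than the acetal forms.

Fallback, setting out from 4, in which the acetal is installed before the benzyl ether exists:
- Acetylation (Ac2O, pyridine) gives 2-bromo-4-formyl-6-methoxyphenyl acetate F3.
- Acetalisation (ethylene glycol, TsOH cat., toluene, Dean–Stark) gives 2-bromo-4-(1,3-dioxolan-2-yl)-6-methoxyphenyl acetate F4.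
- Methanolysis (K2CO3, MeOH) gives 2-bromo-4-(1,3-dioxolan-2-yl)-6-methoxyphenol F5, which is kept away from acid.
- Mitsunobu coupling of F5 with 3 (PPh3, DIAD, THF) rejoins the route at 6.

Step 8. What may go wrong: conjugate hydride delivery to the cinnamate, or epimerisation and β-elimination at C3 through the transient α-aryl aldehyde while the slower of the two esters is still being reduced.

Fallback, setting out from 9, in which the two reductions are separated:
- LiBH4 (THF, 0 °C → rt) reduces the C3 ester while the formyl group is still masked, giving {(2R,3S)-2-[3,5-dimethoxy-4-(triisopropylsilyloxy)phenyl]-5-(1,3-dioxolan-2-yl)-7-methoxy-2,3-dihydro-1-benzofuran-3-yl}methanol F6.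
- Acetal hydrolysis (PPTS, acetone–H2O) gives (2R,3S)-2-[3,5-dimethoxy-4-(triisopropylsilyloxy)phenyl]-3-(hydroxymethyl)-7-methoxy-2,3-dihydro-1-benzofuran-5-carbaldehyde F7.
- Wittig olefination with 11 gives ethyl (E)-3-{(2R,3S)-2-[3,5-dimethoxy-4-(triisopropylsilyloxy)phenyl]-3-(hydroxymethyl)-7-methoxy-2,3-dihydro-1-benzofuran-5-yl}prop-2-enoate F8.
- i-Bu2AlH reduction of this single enoate ester at −78 °C rejoins the route at 13.

**Further compounds**

F1 | step 5 | ethyl 2-[2-{[3,5-dimethoxy-4-(triisopropylsilyloxy)benzyl]oxy}-5-(1,3-dioxolan-2-yl)-3-methoxyphenyl]acetate | CCOC(=O)Cc1cc(C2OCCO2)cc(OC)c1OCc1cc(OC)c(O[Si](C(C)C)(C(C)C)C(C)C)c(OC)c1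
F2 | step 5 | ethyl 2-diazo-2-[2-{[3,5-dimethoxy-4-(triisopropylsilyloxy)benzyl]oxy}-5-(1,3-dioxolan-2-yl)-3-methoxyphenyl]acetate | CCOC(=O)C(=[N+]=[N-])c1cc(C2OCCO2)cc(OC)c1OCc1cc(OC)c(O[Si](C(C)C)(C(C)C)C(C)C)c(OC)c1
F3 | step 4 | 2-bromo-4-formyl-6-methoxyphenyl acetate | COc1cc(C=O)cc(Br)c1OC(C)=O
F4 | step 4 | 2-bromo-4-(1,3-dioxolan-2-yl)-6-methoxyphenyl acetate | COc1cc(C2OCCO2)cc(Br)c1OC(C)=O
F5 | step 4 | 2-bromo-4-(1,3-dioxolan-2-yl)-6-methoxyphenol | COc1cc(C2OCCO2)cc(Br)c1O
F6 | step 8 | {(2R,3S)-2-[3,5-dimethoxy-4-(triisopropylsilyloxy)phenyl]-5-(1,3-dioxolan-2-yl)-7-methoxy-2,3-dihydro-1-benzofuran-3-yl}methanol | COc1cc([C@@H]2Oc3c(OC)cc(C4OCCO4)cc3[C@H]2CO)cc(OC)c1O[Si](C(C)C)(C(C)C)C(C)C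
F7 | step 8 | (2R,3S)-2-[3,5-dimethoxy-4-(triisopropylsilyloxy)phenyl]-3-(hydroxymethyl)-7-methoxy-2,3-dihydro-1-benzofuran-5-carbaldehyde | COc1cc([C@@H]2Oc3c(OC)cc(C=O)cc3[C@H]2CO)cc(OC)c1O[Si](C(C)C)(C(C)C)C(C)C
F8 | step 8 | ethyl (E)-3-{(2R,3S)-2-[3,5-dimethoxy-4-(triisopropylsilyloxy)phenyl]-3-(hydroxymethyl)-7-methoxy-2,3-dihydro-1-benzofuran-5-yl}prop-2-enoate | COc1cc([C@@H]2Oc3c(OC)cc(/C=C/C(=O)OCC)cc3[C@H]2CO)cc(OC)c1O[Si](C(C)C)(C(C)C)C(C)C
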